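**Retrosynthetic overview**
Numbering follows 3,7-dioxabicyclo[3.3.0]octane: C1 (OAc), C2 (aryl), O3, C4, C5 (H), C6 (aryl), O7, C8. Ring A is C1-C5-C6-O7-C8 and ring B is C1-C2-O3-C4-C5.
Enabling feature: C2 is bonded to ring oxygen O3 and lies next to the C1–O bond, cis to it on the convex face. This makes it a 1,2-cis C-aryl "glycoside" of ring B, and its retron is the exo epoxide of a C1=C2 enol ether.
Key disconnection: the C2–aryl bond, the C1–O bond and the acetate all come in one flask from enol ether 10 (two stereocentres) and a triarylalane, by epoxidation, syn aryl transfer and acetylation of the aluminium alkoxide.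
Ring order: ring A is closed first, by titanocene-mediated 5-exo-dig radical cyclisation of epoxy propargyl ether 5. Ring B is closed second, from ketone 8, by alkylidene-carbene O–H insertion.
Absolute configuration: only C6 is set by catalysis, in the Sharpless kinetic-resolution epoxidation of 3. C5, C1 and C2 are relayed from it.

Key step: step 9

Remark: Ar = 3-methoxy-4-(triisopropylsilyloxy)phenyl; DMDO is used as a dried stock solution in acetone and counts as a reagent; the sense of induction in step 3 is taken from the usual Sharpless model (aryl ranks above vinyl in the descriptors).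

Step 1
Reactants: 1 vanillin
Product: 2 3-methoxy-4-(triisopropylsilyloxy)benzaldehyde
Conditions: TIPSCl, imidazole, DMF, rt
Reagents that add atoms: triisopropylsilyl chloride, CC(C)[Si](Cl)(C(C)C)C(C)C
Why: Imidazole-promoted silyl ether formation on the phenol gives a bulky TIPS ether that should survive the alkoxide, organometallic, titanocene and dioxirane steps and leave with fluoride without touching the acetate.

Step 2
Reactants: 2 3-methoxy-4-(triisopropylsilyloxy)benzaldehyde
Product: 3 rac-1-Ar-prop-2-en-1-ol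
Conditions: vinylmagnesium bromide, THF, −78 → 0 °C; aq NH4Cl
Reagents that add atoms: vinylmagnesium bromide, C=C[Mg]Br
Why: Grignard 1,2-addition to a non-enolisable aromatic aldehyde forms the carbinol centre (future C6) as a racemate, which is resolved in step 3.

Step 3
Reactants: 3 rac-1-Ar-prop-2-en-1-ol
Product: 4 (R)-Ar[(2S)-oxiran-2-yl]methanol (anti epoxy alcohol)
Conditions: Ti(OiPr)4 (0.1 equiv), D-(−)-DIPT (0.12 equiv), t-BuOOH (0.45 equiv), 4 Å MS, CH2Cl2, −20 °C
Reagents that add atoms: tert-butyl hydroperoxide, CC(C)(C)OO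
Why: In a Sharpless asymmetric epoxidation run as a kinetic resolution, D-(−)-DIPT makes the (S)-alcohol the fast-reacting enantiomer and should give the anti epoxy alcohol, which fixes C6, while the reagent-controlled oxirane carbon is erased again in step 5.

Step 4
Reactants: 4 (R)-Ar[(2S)-oxiran-2-yl]methanol
Product: 5 (2S)-2-[(R)-Ar(prop-2-yn-1-yloxy)methyl]oxirane
Conditions: NaH, propargyl bromide, Bu4NI (cat.), THF, 0 °C
Reagents that add atoms: propargyl bromide, C#CCBr
Why: Williamson etherification of the sodium alkoxide with an unhindered propargylic bromide is run cold in an aprotic solvent so that alkylation outruns Payne rearrangement, and no stereocentre is touched.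

Step 5
Reactants: 5 (2S)-2-[(R)-Ar(prop-2-yn-1-yloxy)methyl]oxirane
Product: 7 [(2S,3R)-2-Ar-4-methylideneoxolan-3-yl]methanol, via C5 radical 6 (not isolated)
Conditions: Cp2TiCl2 (2.2 equiv), Zn dust, THF, rt, slow addition of the Cp2TiCl solution; aq NaH2PO4
Reagents that add atoms: none
Why: Nugent–RajanBabu reductive epoxide opening by trivalent titanium gives the secondary radical at C5, which closes ring A by 5-exo-dig addition to the alkyne, and C5 is set trans to the C6 aryl group because the CH2O[Ti] arm lies anti to the aryl group in the cyclisation transition state.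

Step 6
Reactants: 7 [(2S,3R)-2-Ar-4-methylideneoxolan-3-yl]methanol
Product: 8 (4R,5S)-4-(hydroxymethyl)-5-Ar-oxolan-3-one
Conditions: OsO4 (cat.), NaIO4, 2,6-lutidine, dioxane–H2O, rt
Reagents that add atoms: osmium tetroxide (oxygen carrier), O=[Os](=O)(=O)=O; sodium periodate (terminal oxidant), [Na+].[O-]I(=O)(=O)=O
Why: Lemieux–Johnson cleavage removes only the terminal alkene carbon and spares the electron-rich arene better than ozone, while lutidine buffering protects the epimerisable C5 centre, which in any case prefers the trans arrangement.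

Step 7
Reactants: 8 (4R,5S)-4-(hydroxymethyl)-5-Ar-oxolan-3-one
Product: 10 (5R,6S)-6-Ar-3,7-dioxabicyclo[3.3.0]oct-1-ene, via alkylidene carbene 9 (not isolated)
Conditions: TMSCHN2 (2.4 equiv), n-BuLi (2.3 equiv), THF, −78 °C; then 8, −78 → 0 °C
Reagents that add atoms: trimethylsilyldiazomethane, C[Si](C)(C)C=[N+]=[N-]
Why: Colvin-type olefination with lithiated TMSCHN2 gives, after loss of silanolate and N2, the exocyclic alkylidene carbene, which is trapped by 1,5 O–H insertion of the neighbouring hydroxymethyl group (the known route from β-oxy ketones to 2,3-dihydrofurans) and so closes ring B without forming or touching a stereocentre.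

Step 8
Reactants: 11 4-bromo-2-methoxyphenol
Product: 12 (4-bromo-2-methoxyphenoxy)triisopropylsilane
Conditions: TIPSCl, imidazole, DMF, rt
Reagents that add atoms: triisopropylsilyl chloride, CC(C)[Si](Cl)(C(C)C)C(C)C
Why: Silyl ether protection as in step 1 places the bromine para to the oxygen and thereby fixes the regiochemistry of the later aryl transfer.

Step 9
Reactants: 10 (5R,6S)-6-Ar-3,7-dioxabicyclo[3.3.0]oct-1-ene; 12 (4-bromo-2-methoxyphenoxy)triisopropylsilane
Product: 17 (1S,2R,5R,6S)-2,6-di-Ar-3,7-dioxabicyclo[3.3.0]octan-1-yl acetate, via aryllithium 13 (not isolated), via triarylalane 14 (not isolated), via exo-epoxide 15 (not isolated), via aluminium alkoxide 16 (not isolated)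
Conditions: (a) 12, n-BuLi, Et2O, −78 °C; AlCl3 (0.33 equiv), → rt, toluene; (b) 10, DMDO, acetone–CH2Cl2, −78 → 0 °C, volatiles removed; (c) 14 (1.5 equiv), toluene–CH2Cl2, −78 → 0 °C; (d) Ac2O, pyridine, DMAP, → rt
Reagents that add atoms: dimethyldioxirane, CC1(C)OO1; acetic anhydride, CC(=O)OC(C)=O
Why: DMDO transfers oxygen to the electron-rich C1=C2 enol ether to give 15, the alane binds the oxirane oxygen, the C2–O bond ionises with help from O3 to an oxocarbenium–aluminate ion pair, an aryl group migrates from aluminium to C2 inside this pair, and alkoxide 16 is acetylated in the same flask. The closest known chemistry is the epoxidation of glycals to 1,2-anhydro sugars, their syn (1,2-cis) opening by triorganoalanes to C-glycosides, and the in situ acetylation of aluminium alkoxides with Ac2O, pyridine and DMAP known from reductive acetylation of esters. No ring of the target is closed here, since the only ring formed is the transient oxirane (concerted syn oxygen transfer), which is opened again. C1 is controlled by C5, because oxygen can add only to the face that carries H5 (the other face would give a trans-fused bicyclo[3.3.0]octane), and C2 is controlled by C1, because the aryl group is delivered from the aluminium held on the C1 oxygen and therefore arrives cis to it, which is also the convex face. Chemoselectivity for the enol ether over the arene and the benzylic ether rests on its much higher nucleophilicity towards DMDO at low temperature, regioselective opening at C2 rests on cation stabilisation by O3, and keeping a non-participating alkoxide rather than an acetate on C1 while the C–C bond forms avoids the dioxolenium ion that would steer the aryl group to the concave face.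

Step 10
Reactants: 17 (1S,2R,5R,6S)-2,6-di-Ar-3,7-dioxabicyclo[3.3.0]octan-1-yl acetate
Product: 18 1-acetoxypinoresinol, (1S,2R,5R,6S)-2,6-bis(4-hydroxy-3-methoxyphenyl)-3,7-dioxabicyclo[3.3.0]octan-1-yl acetate
Conditions: TBAF, AcOH (1:1), THF, 0 °C
Reagents that add atoms: none
Why: Fluoride-induced desilylation of both aryl TIPS ethers is buffered with AcOH so that the phenoxides are protonated at once and neither acetate transfer nor epimerisation of the sensitive benzylic ethers should occur.

**Compound list**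
1 | vanillin | COc1cc(C=O)ccc1O | starting material
2 | 3-methoxy-4-(triisopropylsilyloxy)benzaldehyde | COc1cc(C=O)ccc1O[Si](C(C)C)(C(C)C)C(C)C | intermediate
3 | rac-1-Ar-prop-2-en-1-ol | COc1cc(C(O)C=C)ccc1O[Si](C(C)C)(C(C)C)C(C)C | intermediate
4 | (R)-Ar[(2S)-oxiran-2-yl]methanol | COc1cc([C@@H](O)[C@@H]2CO2)ccc1O[Si](C(C)C)(C(C)C)C(C)C | intermediate
5 | (2S)-2-[(R)-Ar(prop-2-yn-1-yloxy)methyl]oxirane | COc1cc([C@@H](OCC#C)[C@@H]2CO2)ccc1O[Si](C(C)C)(C(C)C)C(C)C | intermediate
6 | β-titanoxy C5 radical (Cp2TiCl alkoxide) | COc1cc([C@@H](OCC#C)[CH]CO[Ti](Cl)(C2C=CC=C2)C2C=CC=C2)ccc1O[Si](C(C)C)(C(C)C)C(C)C | intermediate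
7 | [(2S,3R)-2-Ar-4-methylideneoxolan-3-yl]methanol | COc1cc([C@H]2OCC(=C)[C@@H]2CO)ccc1O[Si](C(C)C)(C(C)C)C(C)C | intermediate
8 | (4R,5S)-4-(hydroxymethyl)-5-Ar-oxolan-3-one | COc1cc([C@H]2OCC(=O)[C@@H]2CO)ccc1O[Si](C(C)C)(C(C)C)C(C)C | intermediate
9 | exocyclic alkylidene carbene of 8 | COc1cc([C@H]2OCC(=[C])[C@@H]2CO)ccc1O[Si](C(C)C)(C(C)C)C(C)C | intermediate
10 | (5R,6S)-6-Ar-3,7-dioxabicyclo[3.3.0]oct-1-ene | COc1cc([C@H]2OCC3=COC[C@H]23)ccc1O[Si](C(C)C)(C(C)C)C(C)C | intermediate
11 | 4-bromo-2-methoxyphenol | COc1cc(Br)ccc1O | starting material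
12 | (4-bromo-2-methoxyphenoxy)triisopropylsilane | COc1cc(Br)ccc1O[Si](C(C)C)(C(C)C)C(C)C | intermediate
13 | Ar-lithium | COc1cc([Li])ccc1O[Si](C(C)C)(C(C)C)C(C)C | intermediate
14 | tri-Ar-alane | COc1cc(ccc1O[Si](C(C)C)(C(C)C)C(C)C)[Al](c1ccc(O[Si](C(C)C)(C(C)C)C(C)C)c(OC)c1)c1ccc(O[Si](C(C)C)(C(C)C)C(C)C)c(OC)c1 | intermediate
15 | exo (convex-face) 1,2-epoxide of 10, oxygen cis to H5 | COc1cc([C@H]2OC[C@@]34O[C@H]4OC[C@H]23)ccc1O[Si](C(C)C)(C(C)C)C(C)C | intermediate
16 | di-Ar-aluminium alkoxide of the C1 tertiary alcohol, aryl at C2 exo | COc1cc([C@H]2OC[C@]3(O[Al](c4ccc(O[Si](C(C)C)(C(C)C)C(C)C)c(OC)c4)c4ccc(O[Si](C(C)C)(C(C)C)C(C)C)c(OC)c4)[C@@H](c4ccc(O[Si](C(C)C)(C(C)C)C(C)C)c(OC)c4)OC[C@H]23)ccc1O[Si](C(C)C)(C(C)C)C(C)C | intermediate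
17 | (1S,2R,5R,6S)-2,6-di-Ar-3,7-dioxabicyclo[3.3.0]octan-1-yl acetate | COc1cc([C@H]2OC[C@]3(OC(C)=O)[C@@H](c4ccc(O[Si](C(C)C)(C(C)C)C(C)C)c(OC)c4)OC[C@H]23)ccc1O[Si](C(C)C)(C(C)C)C(C)C | intermediate
18 | 1-acetoxypinoresinol | COc1cc([C@H]2OC[C@]3(OC(C)=O)[C@@H](c4ccc(O)c(OC)c4)OC[C@H]23)ccc1O | target

**Step count and risks**
Total steps: 10. Longest linear sequence: 9 (steps 1–7, 9, 10).

Steps most likely to fail:

Step 9. The strained anhydro intermediate may ionise and be hydrolysed or rearrange before the aryl group is transferred. Aryl migration from an ether-solvated alane may be slow, and acetylation of the hindered aluminium alkoxide may stall.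
- The fallback sets out from 10 and comes back at 17.
- Enol ether 10 is epoxidised as before to 15, which is hydrolysed in wet THF to the lactol (1S,5R,6S)-6-Ar-3,7-dioxabicyclo[3.3.0]octane-1,2-diol F1.
- An excess of the Grignard reagent Ar-magnesium bromide F2 (from 12 and Mg in THF) adds to the open α-hydroxy aldehyde form under Cram chelate control, from the side of the C8 methylene group. This should give the triol (3S,4R,5S)-3-[(R)-Ar(hydroxy)methyl]-4-(hydroxymethyl)-5-Ar-oxolan-3-ol F3.
- Mitsunobu cyclodehydration (PPh3, DIAD, THF) activates the primary alcohol and lets the benzylic hydroxyl close ring B (5-exo-tet, C2 retained). The product is the tertiary alcohol (1S,2R,5R,6S)-2,6-di-Ar-3,7-dioxabicyclo[3.3.0]octan-1-ol F4.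
- F4 is acetylated with Ac2O, DMAP and Et3N to give 17.

Step 7. The ketone may undergo enolisation, retro-aldol loss of formaldehyde or β-elimination under the basic conditions. Ring expansion of the cyclic carbene by 1,2-shift may also compete with O–H insertion.
- The fallback avoids the carbene. It sets out from 8 and comes back at 10.
- Wittig methoxymethylenation (Ph3PCH2OMe chloride, KHMDS, THF) gives the enol ether [(2S,3R)-2-Ar-4-(methoxymethylidene)oxolan-3-yl]methanol F5.
- PPTS in CH2Cl2 adds the free hydroxyl to the protonated enol ether and gives the cis-fused acetal (1R,5R,6S)-2-methoxy-6-Ar-3,7-dioxabicyclo[3.3.0]octane F6.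
- TMSOTf and iPr2NEt then eliminate the methoxy group to give 10.

Step 5. The radical may be reduced to an organotitanium species before it cyclises, with β-elimination to the deoxygenated allyl ether. Trans selectivity at C5 may also be incomplete.
- The fallback sets out from 3 and comes back at 7.
- Sharpless kinetic resolution with L-(+)-DIPT, taken past half conversion, leaves (S)-1-Ar-prop-2-en-1-ol F7.
- Propargylation (NaH, propargyl bromide) gives the enyne (S)-1-Ar-prop-2-en-1-yl prop-2-yn-1-yl ether F8.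
- Borylative enyne cyclisation (Pd(OAc)2, B2pin2, MeOH, toluene, 50 °C) gives (2S,3S)-2-Ar-4-methylidene-3-[(4,4,5,5-tetramethyl-1,3,2-dioxaborolan-2-yl)methyl]oxolane F9.
- F9 is oxidised with NaBO3 to give 7.

**Further compounds**
F1 | step 9 | (1S,5R,6S)-6-Ar-3,7-dioxabicyclo[3.3.0]octane-1,2-diol (mixture at C2) | COc1cc([C@H]2OC[C@]3(O)C(O)OC[C@H]23)ccc1O[Si](C(C)C)(C(C)C)C(C)C
F2 | step 9 | Ar-magnesium bromide | COc1cc([Mg]Br)ccc1O[Si](C(C)C)(C(C)C)C(C)C
F3 | step 9 | (3S,4R,5S)-3-[(R)-Ar(hydroxy)methyl]-4-(hydroxymethyl)-5-Ar-oxolan-3-ol | COc1cc([C@H]2OC[C@](O)([C@H](O)c3ccc(O[Si](C(C)C)(C(C)C)C(C)C)c(OC)c3)[C@@H]2CO)ccc1O[Si](C(C)C)(C(C)C)C(C)C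
F4 | step 9 | (1S,2R,5R,6S)-2,6-di-Ar-3,7-dioxabicyclo[3.3.0]octan-1-ol | COc1cc([C@H]2OC[C@]3(O)[C@@H](c4ccc(O[Si](C(C)C)(C(C)C)C(C)C)c(OC)c4)OC[C@H]23)ccc1O[Si](C(C)C)(C(C)C)C(C)C
F5 | step 7 | [(2S,3R)-2-Ar-4-(methoxymethylidene)oxolan-3-yl]methanol (alkene isomers) | COc1cc([C@H]2OCC(=COC)[C@@H]2CO)ccc1O[Si](C(C)C)(C(C)C)C(C)C
F6 | step 7 | (1R,5R,6S)-2-methoxy-6-Ar-3,7-dioxabicyclo[3.3.0]octane (mixture at C2) | COc1cc([C@H]2OC[C@@H]3C(OC)OC[C@H]23)ccc1O[Si](C(C)C)(C(C)C)C(C)C
F7 | step 5 | (S)-1-Ar-prop-2-en-1-ol | COc1cc([C@@H](O)C=C)ccc1O[Si](C(C)C)(C(C)C)C(C)C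
F8 | step 5 | (S)-1-Ar-prop-2-en-1-yl prop-2-yn-1-yl ether | COc1cc([C@@H](OCC#C)C=C)ccc1O[Si](C(C)C)(C(C)C)C(C)C
F9 | step 5 | (2S,3S)-2-Ar-4-methylidene-3-[(4,4,5,5-tetramethyl-1,3,2-dioxaborolan-2-yl)methyl]oxolane | COc1cc([C@H]2OCC(=C)[C@@H]2CB3OC(C)(C)C(C)(C)O3)ccc1O[Si](C(C)C)(C(C)C)C(C)C
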